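**Retrosynthetic overview**
1. Feature: the only stereocentre is the benzylic carbon of the 1-arylpropyl unit. It carries the ester oxygen, the benzene ring (3-OH, 4-OMe, 5-OMe) and an ethyl group. If the ethyl is read as a reduced vinyl group, this carbon is the branched end of a 3-arylallyl system.
2. Key disconnection: the benzylic C–O bond, formed with allylic transposition from the achiral (Z)-cinnamyl trichloroacetimidate 7 and the complete diester acid 15 under [(COP)Pd(OAc)]2. Only vinyl-to-ethyl reduction and O-desilylation follow.
3. Imidate 7 comes from aldehyde 1 by silylation, Still–Gennari olefination, i-Bu2AlH reduction and addition to Cl3CCN.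
4. Acid 15 comes from crotonaldehyde via (Z)-2-iodobut-2-en-1-ol. Carbonylation to a 4-methoxybenzyl ester precedes angeloylation, so zerovalent palladium never meets an allylic ester, and acidolysis then frees the acid.
5. Rings: none is formed; the benzene ring is bought with 1.

Key step: step 10

Abbreviation: COP is the C,N-bound cyclopalladated ligand [η5-2-((S)-4-isopropyl-4,5-dihydrooxazol-2-yl)cyclopentadienyl](η4-tetraphenylcyclobutadiene)cobalt.

Assumption: the (Rp,S) catalyst, taken here to convert (Z)-3-alkylallyl imidates into (R)-3-acyloxy-1-alkenes, is assumed to attack the same alkene face of 7; that face is named S only because aryl outranks vinyl whereas alkyl does not, and the mirror-image (Sp,R) catalyst is used if a trial shows the opposite sense.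

**Step 1**
Reactants: 1 3-hydroxy-4,5-dimethoxybenzaldehyde
Product: 2 3-(tert-butyldimethylsilyloxy)-4,5-dimethoxybenzaldehyde
Conditions: TBSCl, imidazole, DMF, rt
Reagents that add atoms: tert-butyldimethylsilyl chloride (TBSCl), CC(C)(C)[Si](C)(C)Cl
Why: Imidazole-promoted silyl ether protection of a phenol, needed because a free phenol would add to Cl3CCN in step 4 and would compete as a nucleophile in step 10.

**Step 2**
Reactants: 2 3-(tert-butyldimethylsilyloxy)-4,5-dimethoxybenzaldehyde; 3 methyl bis(2,2,2-trifluoroethyl)phosphonoacetate
Product: 4 methyl (Z)-3-[3-(tert-butyldimethylsilyloxy)-4,5-dimethoxyphenyl]prop-2-enoate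
Conditions: 3, KN(SiMe3)2, 18-crown-6, THF, −78 °C; then 2
Reagents that add atoms: none
Why: In the Still–Gennari variant of the Horner–Wadsworth–Emmons olefination the electron-poor phosphonate and the dissociated potassium ion make elimination faster than reversal of the kinetic adduct, so the Z cinnamate should dominate, aromatic aldehydes being favourable substrates.

**Step 3**
Reactants: 4 methyl (Z)-3-[3-(tert-butyldimethylsilyloxy)-4,5-dimethoxyphenyl]prop-2-enoate
Product: 5 (Z)-3-[3-(tert-butyldimethylsilyloxy)-4,5-dimethoxyphenyl]prop-2-en-1-ol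
Conditions: i-Bu2AlH (2.5 equiv), CH2Cl2, −78 °C; aq. potassium sodium tartrate
Reagents that add atoms: none
Why: i-Bu2AlH performs a 1,2-reduction of the enoate to the allylic alcohol and leaves the Z alkene and the aryl silyl ether untouched at low temperature.

**Step 4**
Reactants: 5 (Z)-3-[3-(tert-butyldimethylsilyloxy)-4,5-dimethoxyphenyl]prop-2-en-1-ol; 6 trichloroacetonitrile
Product: 7 (Z)-3-[3-(tert-butyldimethylsilyloxy)-4,5-dimethoxyphenyl]allyl 2,2,2-trichloroacetimidate
Conditions: Cl3CCN (1.5 equiv), DBU (10 mol %), dry CH2Cl2, 0 °C; short plug of Et3N-washed SiO2, used at once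
Reagents that add atoms: none
Why: Base-catalysed addition of the alcohol to the electron-poor nitrile (trichloroacetimidate formation) breaks no bond at the allyl unit, so the Z geometry is kept, and immediate use limits rearrangement on storage.

**Step 5**
Reactants: 8 (E)-crotonaldehyde
Product: 9 (Z)-2-iodobut-2-enal
Conditions: I2, K2CO3, DMAP (20 mol %), THF–H2O (1:1), rt; aq. Na2S2O3
Reagents that add atoms: iodine, II
Why: In this Baylis–Hillman-type α-iodination DMAP adds in conjugate fashion, the enolate is iodinated and DMAP is expelled, which leaves the formyl group trans to the methyl group and iodine cis to it.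

**Step 6**
Reactants: 9 (Z)-2-iodobut-2-enal
Product: 10 (Z)-2-iodobut-2-en-1-ol
Conditions: NaBH4, MeOH, 0 °C
Reagents that add atoms: none
Why: Borohydride 1,2-reduction of the α-iodoenal is fast and leaves the C–I bond and the alkene geometry unchanged.

**Step 7**
Reactants: 10 (Z)-2-iodobut-2-en-1-ol
Product: 11 4-methoxybenzyl (Z)-2-(hydroxymethyl)but-2-enoate
Conditions: CO (1 atm), PdCl2(PPh3)2 (5 mol %), 4-MeOC6H4CH2OH (6 equiv), Et3N, DMF, 60 °C
Reagents that add atoms: carbon monoxide, [C-]#[O+]; 4-methoxybenzyl alcohol, COc1ccc(CO)cc1
Why: In this palladium-catalysed alkoxycarbonylation of a vinyl iodide, oxidative addition to zerovalent palladium and CO insertion proceed with retention, so the carboxyl carbon takes the place of iodine cis to the methyl group, and the excess benzylic alcohol outcompetes the substrate hydroxyl for the acylpalladium.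

**Step 8**
Reactants: 11 4-methoxybenzyl (Z)-2-(hydroxymethyl)but-2-enoate; 12 angelic acid, (Z)-2-methylbut-2-enoic acid
Product: 14 4-methoxybenzyl (Z)-2-{[(Z)-2-methylbut-2-enoyl]oxymethyl}but-2-enoate, via angelic 2,4,6-trichlorobenzoic anhydride 13 (not isolated)
Conditions: 12, 2,4,6-Cl3C6H2COCl, Et3N, PhMe, rt; then 11, 75 °C (no DMAP)
Reagents that add atoms: 2,4,6-trichlorobenzoyl chloride, O=C(Cl)c1c(Cl)cc(Cl)cc1Cl (its acyl group is held only in 13 and leaves again)
Why: In this Yamaguchi-type mixed-anhydride esterification the hindered aroyl carbonyl directs the primary alcohol to the angeloyl carbonyl, omitting a nucleophilic catalyst avoids the addition–elimination path from angelate to tiglate, and the allylic C–O bond of 11 is not broken, so both Z alkenes persist.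

**Step 9**
Reactants: 14 4-methoxybenzyl (Z)-2-{[(Z)-2-methylbut-2-enoyl]oxymethyl}but-2-enoate
Product: 15 (Z)-2-{[(Z)-2-methylbut-2-enoyl]oxymethyl}but-2-enoic acid
Conditions: CF3CO2H–CH2Cl2 (1:9), anisole, 0 °C
Reagents that add atoms: none
Why: Acidolysis of the 4-methoxybenzyl ester proceeds through the stabilised benzyl cation, which anisole traps, and the acidic medium avoids the base-induced vinylogous elimination of angelate that a fluoride- or hydroxide-labile ester would risk.

**Step 10**
Reactants: 7 (Z)-3-[3-(tert-butyldimethylsilyloxy)-4,5-dimethoxyphenyl]allyl 2,2,2-trichloroacetimidate; 15 (Z)-2-{[(Z)-2-methylbut-2-enoyl]oxymethyl}but-2-enoic acid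
Product: 16 (S)-1-[3-(tert-butyldimethylsilyloxy)-4,5-dimethoxyphenyl]allyl (Z)-2-{[(Z)-2-methylbut-2-enoyl]oxymethyl}but-2-enoate
Conditions: [(Rp,S)-(COP)Pd(OAc)]2 (2.5 mol %), 15 (2 equiv), CH2Cl2, 23 °C; excess 15 recovered by aq. NaHCO3 extraction
Reagents that add atoms: none
Why: The imidate nitrogen of 7 binds the divalent palladium of the planar-chiral palladacycle and draws the Z alkene onto the metal; the carboxylate of 15 attacks the aryl-bearing alkene carbon from the face away from palladium (anti-oxypalladation) to give a transient six-membered N,C-chelated alkylpalladium species, and syn-deoxypalladation then releases trichloroacetamide and leaves the double bond at the chain end. The closest known reaction type is the catalytic enantioselective SN2' esterification of (Z)-allylic trichloroacetimidates with carboxylic acids under this same acetate-bridged dimer, established mainly for 3-alkyl substrates and simple acids, so the 3-aryl group and the α-branched enoic acid stretch its scope and a higher loading is planned. No ring is closed in 16. The single new stereocentre, the benzylic carbon (S), is controlled by the catalyst alone: the tetraphenylcyclobutadiene floor and the isopropyloxazoline let the chelated Z alkene bind through one face, and attack is anti to the metal. The step needs branched SN2' substitution rather than linear substitution, ionisation or [3,3] rearrangement: chelation puts palladium on the central carbon so that only the distal benzylic carbon is open to the nucleophile, Z imidates rearrange slowly under this catalyst, and cation formation is held back by the weak acid, the solvent of low polarity and a 4-methoxy group that its two ortho neighbours twist out of conjugation. The TBS ether keeps the phenol from competing as a nucleophile, and the two trisubstituted enoates of 15 are too electron-poor and hindered to bind the metal.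

**Step 11**
Reactants: 16 (S)-1-[3-(tert-butyldimethylsilyloxy)-4,5-dimethoxyphenyl]allyl (Z)-2-{[(Z)-2-methylbut-2-enoyl]oxymethyl}but-2-enoate
Product: 17 (S)-1-[3-(tert-butyldimethylsilyloxy)-4,5-dimethoxyphenyl]propyl (Z)-2-{[(Z)-2-methylbut-2-enoyl]oxymethyl}but-2-enoate
Conditions: H2 (1 atm), RhCl(PPh3)3 (5 mol %), PhMe, rt
Reagents that add atoms: none
Why: Homogeneous hydrogenation with RhCl(PPh3)3 discriminates strongly by alkene substitution, so the monosubstituted vinyl group should be reduced while the two trisubstituted enoates stay uncoordinated, and benzylic C–O hydrogenolysis, a risk with heterogeneous palladium, should not intervene, so the stereocentre is untouched.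

**Step 12**
Reactants: 17 (S)-1-[3-(tert-butyldimethylsilyloxy)-4,5-dimethoxyphenyl]propyl (Z)-2-{[(Z)-2-methylbut-2-enoyl]oxymethyl}but-2-enoate
Product: 18 (S)-1-(3-hydroxy-4,5-dimethoxyphenyl)propyl (Z)-2-{[(Z)-2-methylbut-2-enoyl]oxymethyl}but-2-enoate (CNP0282120.1)
Conditions: Bu4NF, AcOH (1:1), THF, 0 °C
Reagents that add atoms: none
Why: Fluoride-induced cleavage of an aryl silyl ether is fast because phenoxide is a good leaving group from silicon, and the acetic acid buffer protonates it at once, so that neither acyl transfer, elimination of angelate nor ionisation of the benzylic ester is provoked.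

**Compound list**
1 | 3-hydroxy-4,5-dimethoxybenzaldehyde | COc1cc(C=O)cc(O)c1OC | starting material
2 | 3-(tert-butyldimethylsilyloxy)-4,5-dimethoxybenzaldehyde | COc1cc(C=O)cc(O[Si](C)(C)C(C)(C)C)c1OC | intermediate
3 | methyl bis(2,2,2-trifluoroethyl)phosphonoacetate | COC(=O)CP(=O)(OCC(F)(F)F)OCC(F)(F)F | starting material
4 | methyl (Z)-3-[3-(tert-butyldimethylsilyloxy)-4,5-dimethoxyphenyl]prop-2-enoate | COC(=O)/C=C\c1cc(O[Si](C)(C)C(C)(C)C)c(OC)c(OC)c1 | intermediate
5 | (Z)-3-[3-(tert-butyldimethylsilyloxy)-4,5-dimethoxyphenyl]prop-2-en-1-ol | OC/C=C\c1cc(O[Si](C)(C)C(C)(C)C)c(OC)c(OC)c1 | intermediate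
6 | trichloroacetonitrile | N#CC(Cl)(Cl)Cl | starting material
7 | (Z)-3-[3-(tert-butyldimethylsilyloxy)-4,5-dimethoxyphenyl]allyl 2,2,2-trichloroacetimidate | N=C(OC/C=C\c1cc(O[Si](C)(C)C(C)(C)C)c(OC)c(OC)c1)C(Cl)(Cl)Cl | intermediate
8 | (E)-crotonaldehyde | C/C=C/C=O | starting material
9 | (Z)-2-iodobut-2-enal | C/C=C(\I)C=O | intermediate
10 | (Z)-2-iodobut-2-en-1-ol | C/C=C(\I)CO | intermediate
11 | 4-methoxybenzyl (Z)-2-(hydroxymethyl)but-2-enoate | C/C=C(/CO)C(=O)OCc1ccc(OC)cc1 | intermediate
12 | angelic acid, (Z)-2-methylbut-2-enoic acid | C/C=C(/C)C(=O)O | starting material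
13 | angelic 2,4,6-trichlorobenzoic anhydride (not isolated) | C/C=C(/C)C(=O)OC(=O)c1c(Cl)cc(Cl)cc1Cl | intermediate
14 | 4-methoxybenzyl (Z)-2-{[(Z)-2-methylbut-2-enoyl]oxymethyl}but-2-enoate | C/C=C(/C)C(=O)OC/C(=C/C)C(=O)OCc1ccc(OC)cc1 | intermediate
15 | (Z)-2-{[(Z)-2-methylbut-2-enoyl]oxymethyl}but-2-enoic acid | C/C=C(/C)C(=O)OC/C(=C/C)C(=O)O | intermediate
16 | (S)-1-[3-(tert-butyldimethylsilyloxy)-4,5-dimethoxyphenyl]allyl (Z)-2-{[(Z)-2-methylbut-2-enoyl]oxymethyl}but-2-enoate | C/C=C(/C)C(=O)OC/C(=C/C)C(=O)O[C@@H](C=C)c1cc(O[Si](C)(C)C(C)(C)C)c(OC)c(OC)c1 | intermediate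
17 | (S)-1-[3-(tert-butyldimethylsilyloxy)-4,5-dimethoxyphenyl]propyl (Z)-2-{[(Z)-2-methylbut-2-enoyl]oxymethyl}but-2-enoate | C/C=C(/C)C(=O)OC/C(=C/C)C(=O)O[C@@H](CC)c1cc(O[Si](C)(C)C(C)(C)C)c(OC)c(OC)c1 | intermediate
18 | (S)-1-(3-hydroxy-4,5-dimethoxyphenyl)propyl (Z)-2-{[(Z)-2-methylbut-2-enoyl]oxymethyl}but-2-enoate | C/C=C(/C)C(=O)OC/C(=C/C)C(=O)O[C@@H](CC)c1cc(O)c(OC)c(OC)c1 | target

**Step count**
Total steps: 12. Longest linear sequence: 8 steps (8 to 18 through steps 5–12). The aryl branch needs 7 steps (steps 1–4 and 10–12).

**The three steps most likely to fail**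

**Step 10.**
- Risk: proton-assisted ionisation of the imidate to an aryl-stabilised allyl cation may outrun the palladium cycle, which would erode both enantioselectivity and branched selectivity. Attack of the α-branched acid on an aryl-bearing carbon may be slow. The imidate may also drift into rearrangement.
- Fallback: it sets out from 2 and 15. Catalytic enantioselective ethyl transfer to 2 (Et2Zn, (2S)-(−)-3-exo-(dimethylamino)isoborneol 5 mol %, toluene, 0 °C) should give (S)-1-[3-(tert-butyldimethylsilyloxy)-4,5-dimethoxyphenyl]propan-1-ol F1.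
- F1 is then acylated with 15 by carbodiimide esterification (EDC·HCl, catalytic DMAP, CH2Cl2, 0 °C). Only the O–H bond changes, so configuration at carbon is retained.
- The fallback comes back to the route at 17. Steps 2–4, 10 and 11 are then not needed.

**Step 11.**
- Risk: a rhodium hydride may move the double bond towards the benzylic carbon, with loss of the stereocentre. The doubly activated allylic and benzylic ester may ionise at the metal. Enoate reduction may set in at long reaction times.
- Fallback: it sets out from 16 and uses metal-free diimide transfer hydrogenation (2-nitrobenzenesulfonyl hydrazide, CH2Cl2, rt). Diimide delivers two hydrogens in a concerted way and prefers the least substituted alkene.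
- It comes back at 17 and makes no new compound (F0).

**Step 7.**
- Risk: the acylpalladium may be captured by the hydroxyl group of 10 or 11 instead of by 4-methoxybenzyl alcohol, which would build up oligoesters. The vinylpalladium may also be lost by β-hydroxide elimination.
- Fallback: it sets out from 10. Deprotonation with n-BuLi and iodine–lithium exchange with t-BuLi (2 equiv, Et2O, −78 °C) should give, with retention, lithium (E)-2-lithiobut-2-en-1-olate F2.
- Carboxylation of F2 with CO2 gives (Z)-2-(hydroxymethyl)but-2-enoic acid F3.
- The carboxylate of F3 is alkylated chemoselectively with 4-methoxybenzyl chloride (KHCO3, DMF, rt), and the route is rejoined at 11.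

**Further compounds**
F1 | step 10 | (S)-1-[3-(tert-butyldimethylsilyloxy)-4,5-dimethoxyphenyl]propan-1-ol | O[C@@H](CC)c1cc(O[Si](C)(C)C(C)(C)C)c(OC)c(OC)c1
F0 | step 11 | none | none
F2 | step 7 | lithium (E)-2-lithiobut-2-en-1-olate | C/C=C(\[Li])CO[Li]
F3 | step 7 | (Z)-2-(hydroxymethyl)but-2-enoic acid | C/C=C(/CO)C(=O)O
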